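**Retrosynthetic overview**

1. The target gibberellin (number thirty-nine of the gibberellin A series; 3β,12α-dihydroxygibberell-16-ene-7,19,20-trioic acid) ⇐ opening of a temporary C20→O12 δ-lactone, ester cleavage, C3 reduction and C4 methylation ⇐ ring A, closed last by Dieckmann condensation (C3–C4).
2. Ring B ⇐ Wolff ring contraction of a cyclohexanone in which C7 is a ring member between C6 and C8; ring D ⇐ 5-exo-dig radical closure C13–C16 onto a propargyl group on C8.
3. Key disconnection: C8–C9 and C5–C10 of that cyclohexanone ⇐ intramolecular Diels–Alder reaction of the dienol ether C5=C6–C7(O)=C8, held in a 2,3-dihydrofuran by a temporary C13–O–C7 bridge, with the Z-acrylate C9=C10–C20. It forms ring C and six-membered ring B and sets C5, C8, C9 and C10.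
4. Enabling feature: ring B is a cyclopentane with the C7 carboxyl exocyclic on C6 between C5 and C8 (a contracted cyclohexanone), C10 carries the activating C20 carboxyl, and C13 is 1,3 to C8 on ring C, so an oxygen on C13 can tie C7 to ring C and later serves as the radical leaving site for ring D.
5. The precursor comes from three pieces (a γ-lactone from one Shi epoxidation, an alkenylboronate, a phosphonoglutarate). Ring order: dihydrofuran (temporary) → rings C and B (six-membered) → lactone lock → ring D → ring B contraction → ring A.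

Key step: step 15

Remark (assumption): the 12α-hydroxyl and the C20 carboxyl are syn-axial on ring C; their δ-lactone is used as internal protection and is assumed to open on saponification, the hydroxy acid being isolated after cold acidification. Advanced intermediates are described with gibberellane numbering (C1–C20) and α/β as in the usual gibberellin drawing.

**Route**

Step 1
Reactants: 1 3-[(tert-butyldimethylsilyl)oxy]propanal; 2 vinylmagnesium bromide
Product: 3 rac-5-[(tert-butyldimethylsilyl)oxy]pent-1-en-3-ol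
Conditions: CH2=CHMgBr, THF, −78 → 0 °C; aq. NH4Cl
Reagents that add atoms: vinylmagnesium bromide, C=C[Mg]Br
Why: Grignard 1,2-addition to the aldehyde gives the racemic allylic alcohol, whose stereocentre is erased in step 2.

Step 2
Reactants: 3 rac-5-[(tert-butyldimethylsilyl)oxy]pent-1-en-3-ol; 4 trimethyl orthoacetate
Product: 6 methyl (4E)-7-[(tert-butyldimethylsilyl)oxy]hept-4-enoate, via mixed ketene acetal 5 (not isolated)
Conditions: MeC(OMe)3, EtCO2H (cat.), 140 °C, MeOH distilled off
Reagents that add atoms: trimethyl orthoacetate, CC(OC)(OC)OC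
Why: Johnson–Claisen [3,3]-sigmatropic rearrangement through a chair transition state with the side chain equatorial should give the E-configured γ,δ-unsaturated ester (C7–C8–C14–C13=C12–C11–C9 chain).

Step 3
Reactants: 6 methyl (4E)-7-[(tert-butyldimethylsilyl)oxy]hept-4-enoate; 7 potassium peroxymonosulfate
Product: 8 methyl 3-[(2S,3S)-3-{2-[(tert-butyldimethylsilyl)oxy]ethyl}oxiran-2-yl]propanoate
Conditions: KHSO5 (as Oxone), 1,2:4,5-di-O-isopropylidene-β-L-erythro-2,3-hexodiulo-2,6-pyranose (enantiomer of the D-fructose-derived Shi ketone, 30 mol %), K2CO3, Bu4NHSO4, MeCN/CH2(OMe)2/aq. buffer pH 10.5, 0 °C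
Reagents that add atoms: potassium peroxymonosulfate, OOS(=O)(=O)[O-].[K+]
Why: Shi asymmetric epoxidation of the trans-disubstituted alkene with the enantiomer of the usual D-fructose-derived ketone should give the (S,S)-epoxide through the spiro transition state, setting C12 and C13.

Step 4
Reactants: 8 methyl 3-[(2S,3S)-3-{2-[(tert-butyldimethylsilyl)oxy]ethyl}oxiran-2-yl]propanoate; 9 lithium hydroxide
Product: 11 (5R)-5-[(1S)-3-[(tert-butyldimethylsilyl)oxy]-1-hydroxypropyl]oxolan-2-one, via epoxy acid 10 (not isolated)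
Conditions: LiOH, THF/H2O, 0 °C; aq. HCl to pH 4; then camphorsulfonic acid (10 mol %), CH2Cl2, 25 °C
Reagents that add atoms: lithium hydroxide, [Li+].[OH-]
Why: Saponification followed by acid-catalysed 5-exo opening of the epoxide by the carboxyl group (epoxy-acid lactonisation) inverts C13 and retains C12, giving the erythro hydroxy γ-lactone.

Step 5
Reactants: 11 (5R)-5-[(1S)-3-[(tert-butyldimethylsilyl)oxy]-1-hydroxypropyl]oxolan-2-one; 12 triisopropylsilyl trifluoromethanesulfonate
Product: 13 (5R)-5-[(1S)-3-[(tert-butyldimethylsilyl)oxy]-1-[(triisopropylsilyl)oxy]propyl]oxolan-2-one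
Conditions: i-Pr3SiOTf, 2,6-lutidine, CH2Cl2, −78 → 0 °C
Reagents that add atoms: triisopropylsilyl trifluoromethanesulfonate, CC(C)[Si](OS(=O)(=O)C(F)(F)F)(C(C)C)C(C)C
Why: Silylation of the secondary alcohol with a silyl triflate and a hindered base installs a group that survives the later fluoride cleavage of the primary silyl ether.

Step 6
Reactants: 13 (5R)-5-[(1S)-3-[(tert-butyldimethylsilyl)oxy]-1-[(triisopropylsilyl)oxy]propyl]oxolan-2-one; 14 3-bromo-1-(trimethylsilyl)prop-1-yne
Product: 15 (3S,5R)-3-[3-(trimethylsilyl)prop-2-yn-1-yl] derivative of lactone 13 (trans isomer; the cis epimer is carried along)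
Conditions: LiN(i-Pr)2, THF, −78 °C; then 14, DMPU, −78 → −40 °C
Reagents that add atoms: 3-bromo-1-(trimethylsilyl)prop-1-yne, C[Si](C)(C)C#CCBr
Why: Lactone enolate alkylation with the propargylic bromide occurs anti to the C5 substituent and introduces C15–C17, the new centre (C8) being planarised in step 7.

Step 7
Reactants: 15 (3S,5R)-3-propargylated lactone; 16 diphenyl chlorophosphate
Product: 17 (5R)-5-[(1S)-3-[(tert-butyldimethylsilyl)oxy]-1-[(triisopropylsilyl)oxy]propyl]-3-[3-(trimethylsilyl)prop-2-yn-1-yl]-4,5-dihydrofuran-2-yl diphenyl phosphate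
Conditions: KN(SiMe3)2, (PhO)2P(O)Cl, THF/HMPA, −78 °C
Reagents that add atoms: diphenyl chlorophosphate, O=P(Cl)(Oc1ccccc1)Oc1ccccc1
Why: O-Phosphorylation of the potassium lactone enolate gives the ketene acetal phosphate, a stable enol electrophile for cross-coupling; the ring fixes C14 cis to oxygen on the C7=C8 bond.

Step 8
Reactants: 18 but-3-ynoic acid; 19 tert-butyl 2,2,2-trichloroacetimidate
Product: 20 tert-butyl but-3-ynoate
Conditions: BF3·OEt2 (cat.), cyclohexane/CH2Cl2, 25 °C
Reagents that add atoms: tert-butyl 2,2,2-trichloroacetimidate, CC(C)(C)OC(=N)C(Cl)(Cl)Cl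
Why: Acid-catalysed tert-butylation with the trichloroacetimidate esterifies without base, so the β,γ-alkynoate is not isomerised to the allenoate.

Step 9
Reactants: 20 tert-butyl but-3-ynoate; 21 pinacolborane
Product: 22 tert-butyl (3E)-4-(4,4,5,5-tetramethyl-1,3,2-dioxaborolan-2-yl)but-3-enoate
Conditions: HBpin, Cp2Zr(H)Cl (5 mol %), CH2Cl2, 25 °C
Reagents that add atoms: pinacolborane, CC1(C)OBOC1(C)C
Why: Cp2Zr(H)Cl-catalysed syn-hydroboration of the terminal alkyne gives the E-alkenylboronate regioselectively (C6=C5–C4–C19 unit).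

Step 10
Reactants: 23 methyl [bis(2,2,2-trifluoroethoxy)phosphoryl]acetate; 24 methyl acrylate
Product: 25 dimethyl 2-[bis(2,2,2-trifluoroethoxy)phosphoryl]pentanedioate (racemic)
Conditions: KOt-Bu (10 mol %), THF, 0 °C, 23 in excess
Reagents that add atoms: methyl acrylate, C=CC(=O)OC
Why: Base-catalysed Michael addition of the acidic phosphonoacetate to the acrylate gives the α-substituted Still–Gennari reagent carrying C10, C20 and C1–C3.

Step 11
Reactants: 17 ketene acetal phosphate; 22 tert-butyl (3E)-4-(4,4,5,5-tetramethyl-1,3,2-dioxaborolan-2-yl)but-3-enoate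
Product: 26 tert-butyl (3E)-4-{(5R)-5-[(1S)-3-[(tert-butyldimethylsilyl)oxy]-1-[(triisopropylsilyl)oxy]propyl]-3-[3-(trimethylsilyl)prop-2-yn-1-yl]-4,5-dihydrofuran-2-yl}but-3-enoate
Conditions: Pd(PPh3)4 (5 mol %), aq. K3PO4, DMF, 50 °C
Reagents that add atoms: boronate 22, CC(C)(C)OC(=O)C/C=C/B1OC(C)(C)C(C)(C)O1
Why: Suzuki–Miyaura coupling of the lactone-derived ketene acetal phosphate with the alkenylboronate proceeds with retention of alkene geometry and gives the 2-dienyl-4,5-dihydrofuran.

Step 12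
Reactants: 26 silylated dienyl dihydrofuran
Product: 27 tert-butyl (3E)-4-{(5R)-5-[(1S)-3-hydroxy-1-[(triisopropylsilyl)oxy]propyl]-3-(prop-2-yn-1-yl)-4,5-dihydrofuran-2-yl}but-3-enoate
Conditions: Bu4NF/AcOH (1:1), THF, 0 → 25 °C
Reagents that add atoms: none
Why: Buffered fluoride cleaves the primary silyl ether and the alkynyl C–Si bond much faster than the hindered secondary triisopropylsilyl ether, and is neither acidic enough to hydrolyse the dienol ether nor basic enough to conjugate the β,γ-unsaturated ester.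

Step 13
Reactants: 27 primary alcohol
Product: 28 tert-butyl (3E)-4-{(5R)-5-[(1S)-3-oxo-1-[(triisopropylsilyl)oxy]propyl]-3-(prop-2-yn-1-yl)-4,5-dihydrofuran-2-yl}but-3-enoate
Conditions: Dess–Martin periodinane, pyridine, CH2Cl2, 0 °C
Reagents that add atoms: none
Why: Pyridine-buffered Dess–Martin oxidation converts the primary alcohol into the C9 aldehyde without touching the acid-labile dienol ether.

Step 14
Reactants: 28 aldehyde; 25 dimethyl 2-[bis(2,2,2-trifluoroethoxy)phosphoryl]pentanedioate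
Product: 29 dimethyl (2Z)-2-{(3S)-3-[(2R)-5-[(1E)-4-tert-butoxy-4-oxobut-1-en-1-yl]-4-(prop-2-yn-1-yl)-2,3-dihydrofuran-2-yl]-3-[(triisopropylsilyl)oxy]propylidene}pentanedioate
Conditions: 25, KN(SiMe3)2, 18-crown-6, THF, −78 °C; then 28
Reagents that add atoms: phosphonate 25, COC(=O)CCC(C(=O)OC)P(=O)(OCC(F)(F)F)OCC(F)(F)F
Why: The Still–Gennari variant of the Horner–Wadsworth–Emmons reaction gives the Z-trisubstituted alkene (C20 ester cis to C11) under kinetic control.

Step 15
Reactants: 29 Z-triene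
Product: 30 Diels–Alder adduct: cyclohexene ring B (C5–C6=C7–C8–C9–C10) cis-fused to ring C with O13 bridging C13 and C7; 5β-H, 5α-CH2CO2t-Bu, 8β-propargyl, 9β-H, 10α-CO2Me, 10β-CH2CH2CO2Me, 12α-OSi(i-Pr)3
Conditions: PhMe (0.01 M), BHT, K2CO3 (solid), 130 °C, sealed tube
Reagents that add atoms: none
Why: Thermal intramolecular Diels–Alder reaction (normal electron demand, concerted, suprafacial on both partners) between the electron-rich 2-alkoxydiene C5=C6–C7(O13)=C8, whose nucleophilic terminus C8 is matched with the β-carbon C9 of the ester-activated Z-alkene C9=C10; the closest precedents are the cis-selective cyclisations of (Z)-undeca-2,8,10-trienoates (four-atom tether) and the cycloadditions of 2-vinyl-dihydrofurans and 2-vinyl-dihydropyrans. Ring C closes through the four-atom tether C14–C13–C12–C11 (six-membered, chair-like, 12-silyloxy group equatorial) and ring B is the cyclohexene of the [4+2] event, so the product is a 6-oxabicyclo[3.2.1]octane in which O13 links C13 to C7. Because C13 of the dihydrofuran carries the tether, the dienophile can reach only the diene face syn to C12, so the C13 stereocentre from the Shi epoxidation fixes the absolute configuration at C8 and C9, and the single carbon C12 can span C13 and C11 only when C11 lies endo over the diene, which takes the cis C20 ester endo as well and places C20 α and C1 β on C10. The ring oxygen locks the C7=C8 geometry with C14 outside and the propargyl CH2 inside, and the E-configured C5=C6 bond puts C4 outside, so the suprafacial addition should give 5β-H, 8β-propargyl and 9β-H together with the two quaternary centres C8 and C10. The step needs cis B/C fusion with the ester endo and an intact Z-dienophile and enol ether; the tether secures the first, and neutral base-buffered conditions the second.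

Step 16
Reactants: 30 Diels–Alder adduct; 31 water
Product: 33 13α-hydroxy-7-oxo 20,12α-lactone (ring B six-membered with C7 ketone; 8β-propargyl; C3 methyl ester and C19 tert-butyl ester side chains), via keto diol 32 (not isolated)
Conditions: 48% aq. HF, MeCN, 0 → 25 °C; then PPTS (10 mol %), PhMe, 80 °C
Reagents that add atoms: water, O
Why: Aqueous acid hydrolyses the bridging enol ether to the C7 ketone and the 13-hydroxyl and removes the silyl group, after which the 12α-hydroxyl, syn-axial to C10 once ring C has flipped, transesterifies the C20 methyl ester to the δ-lactone (any bridged hemiketal stays in equilibrium with the keto diol and drains into the lactone); this differentiates the two hydroxyls and locks ring C in the chair with the propargyl group axial.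

Step 17
Reactants: 33 hydroxy keto lactone; 34 1,1'-thiocarbonyldiimidazole
Product: 35 13-O-(imidazol-1-ylcarbonothioyl) derivative of 33
Conditions: 1,1'-thiocarbonyldiimidazole, DMAP (cat.), ClCH2CH2Cl, 60 °C
Reagents that add atoms: 1,1'-thiocarbonyldiimidazole, S=C(n1ccnc1)n1ccnc1
Why: Acylation of the only free hydroxyl gives the Barton–McCombie radical precursor at C13.

Step 18
Reactants: 35 thiocarbonyl imidazolide
Product: 36 tetracyclic 7-ketone with ring D closed (16-methylene, 13α-H, 20,12α-lactone)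
Conditions: Bu3SnH (syringe pump), AIBN (cat.), PhH, 80 °C
Reagents that add atoms: none
Why: Barton–McCombie C–O homolysis gives the C13 radical, which closes ring D by 5-exo-dig attack on the axial propargyl group (only the β-face is within reach, so H13 ends α), and the vinyl radical is reduced to the exocyclic methylene.

Step 19
Reactants: 36 tetracyclic ketone; 37 2,2,2-trifluoroethyl trifluoroacetate; 38 4-acetamidobenzenesulfonyl azide
Product: 40 6-diazo-7-ketone, via 6-trifluoroacetyl ketone 39 (not isolated)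
Conditions: LiN(SiMe3)2, THF, −78 °C; CF3CO2CH2CF3; then 38, Et3N, H2O, MeCN, 25 °C
Reagents that add atoms: 4-acetamidobenzenesulfonyl azide, CC(=O)Nc1ccc(cc1)S(=O)(=O)N=[N+]=[N-]
Why: Danheiser detrifluoroacetylative diazo transfer; the ketone can enolise only towards C6 because C8 is quaternary, so the diazo group enters regiospecifically.

Step 20
Reactants: 40 diazo ketone; 41 tert-butanol
Product: 43 ring-B-contracted 7-tert-butyl ester (C6 epimer mixture; the 6β-ester is drawn), via ketene 42 (not isolated)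
Conditions: hν (≥ 300 nm), t-BuOH/THF, 2,4,6-collidine (cat.), 25 °C
Reagents that add atoms: tert-butanol, CC(C)(C)O
Why: Photochemical Wolff rearrangement of the s-cis-locked cyclic diazo ketone: loss of N2 with 1,2-shift of C8 from C7 to C6 (retention at C8) contracts ring B to the cyclopentane and the exocyclic ketene is trapped by the alcohol as the C7 ester.

Step 21
Reactants: 43 ring-contracted triester lactone
Product: 44 ring A β-keto tert-butyl ester (3-oxo-19-oate, drawn as the C3=C4 enol)
Conditions: KOt-Bu (2.5 equiv), THF, 0 → 25 °C; AcOH quench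
Reagents that add atoms: none
Why: Dieckmann condensation in which only the C3 methyl ester can serve as acyl acceptor (the tert-butyl esters are poor acceptors and the lactone is out of reach) closes ring A as a trans-fused six-membered ring, the product is protected as its enolate, and C6 should equilibrate to the 6β-ester trans to the C4–C5 bond.

Step 22
Reactants: 44 β-keto ester; 45 iodomethane
Product: 46 4β-methyl-3-oxo 19-tert-butyl ester
Conditions: MeI, K2CO3, acetone, 25 °C
Reagents that add atoms: iodomethane, CI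
Why: C-Alkylation of the β-keto ester enolate should occur on the β-face, anti to the axial C10–C20 bond, as in the classical 4-alkylation of 3-oxo-4-carboxylate A-ring systems, setting quaternary C4 (18-methyl β, 19-ester α).

Step 23
Reactants: 46 3-ketone
Product: 47 3β-alcohol
Conditions: LiB(s-Bu)3H, THF, −78 °C; H2O
Reagents that add atoms: none
Why: The bulky hydride attacks the C3 ketone equatorially from the α-face to give the axial 3β-alcohol, as in reductions of 3-oxogibberellins and 4,4-disubstituted 3-oxo terpenoids.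

Step 24
Reactants: 47 di-tert-butyl ester; 48 trimethylsilyl trifluoromethanesulfonate
Product: 50 target gibberellin 20,12α-lactone (3β-hydroxy 7,19-diacid), via tris(trimethylsilyl) derivative 49 (not isolated)
Conditions: Me3SiOTf, 2,6-lutidine, CH2Cl2, 0 °C; then H2O/THF
Reagents that add atoms: none
Why: Silyl triflate-mediated cleavage of tert-butyl esters (silyl esters formed with loss of isobutene, then hydrolysed) under buffered conditions spares the exocyclic alkene and the lactone.

Step 25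
Reactants: 50 target gibberellin 20,12α-lactone; 9 lithium hydroxide
Product: 51 target gibberellin (3β,12α-dihydroxygibberell-16-ene-7,19,20-trioic acid)
Conditions: LiOH, THF/H2O, 25–40 °C; then aq. HCl to pH 3 at 0 °C, EtOAc extraction
Reagents that add atoms: lithium hydroxide, [Li+].[OH-]
Why: Saponification of the δ-lactone and cold acidification liberate the C20 acid and the 12α-hydroxyl; C19 is present as its carboxylate, which suppresses retro-aldol epimerisation at C3.

**Compound list**

1 | 3-[(tert-butyldimethylsilyl)oxy]propanal | O=CCCO[Si](C)(C)C(C)(C)C | starting material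
2 | vinylmagnesium bromide | C=C[Mg]Br | starting material
3 | rac-5-[(tert-butyldimethylsilyl)oxy]pent-1-en-3-ol | C=CC(O)CCO[Si](C)(C)C(C)(C)C | intermediate
4 | trimethyl orthoacetate | CC(OC)(OC)OC | starting material
5 | mixed ketene acetal, tert-butyl({3-[(1-methoxyethenyl)oxy]pent-4-en-1-yl}oxy)dimethylsilane | C=C(OC)OC(C=C)CCO[Si](C)(C)C(C)(C)C | intermediate
6 | methyl (4E)-7-[(tert-butyldimethylsilyl)oxy]hept-4-enoate | COC(=O)CC/C=C/CCO[Si](C)(C)C(C)(C)C | intermediate
7 | potassium peroxymonosulfate | OOS(=O)(=O)[O-].[K+] | starting material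
8 | methyl 3-[(2S,3S)-3-{2-[(tert-butyldimethylsilyl)oxy]ethyl}oxiran-2-yl]propanoate | COC(=O)CC[C@@H]1O[C@H]1CCO[Si](C)(C)C(C)(C)C | intermediate
9 | lithium hydroxide | [Li+].[OH-] | starting material
10 | 3-[(2S,3S)-3-{2-[(tert-butyldimethylsilyl)oxy]ethyl}oxiran-2-yl]propanoic acid | OC(=O)CC[C@@H]1O[C@H]1CCO[Si](C)(C)C(C)(C)C | intermediate
11 | (5R)-5-[(1S)-3-[(tert-butyldimethylsilyl)oxy]-1-hydroxypropyl]oxolan-2-one | O=C1CC[C@@H](O1)[C@@H](O)CCO[Si](C)(C)C(C)(C)C | intermediate
12 | triisopropylsilyl trifluoromethanesulfonate | CC(C)[Si](OS(=O)(=O)C(F)(F)F)(C(C)C)C(C)C | starting material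
13 | (5R)-5-[(1S)-3-[(tert-butyldimethylsilyl)oxy]-1-[(triisopropylsilyl)oxy]propyl]oxolan-2-one | O=C1CC[C@@H](O1)[C@@H](O[Si](C(C)C)(C(C)C)C(C)C)CCO[Si](C)(C)C(C)(C)C | intermediate
14 | 3-bromo-1-(trimethylsilyl)prop-1-yne | C[Si](C)(C)C#CCBr | starting material
15 | (3S,5R)-5-[(1S)-3-[(tert-butyldimethylsilyl)oxy]-1-[(triisopropylsilyl)oxy]propyl]-3-[3-(trimethylsilyl)prop-2-yn-1-yl]oxolan-2-one | O=C1[C@@H](CC#C[Si](C)(C)C)C[C@@H](O1)[C@@H](O[Si](C(C)C)(C(C)C)C(C)C)CCO[Si](C)(C)C(C)(C)C | intermediate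
16 | diphenyl chlorophosphate | O=P(Cl)(Oc1ccccc1)Oc1ccccc1 | starting material
17 | (5R)-5-[(1S)-3-[(tert-butyldimethylsilyl)oxy]-1-[(triisopropylsilyl)oxy]propyl]-3-[3-(trimethylsilyl)prop-2-yn-1-yl]-4,5-dihydrofuran-2-yl diphenyl phosphate | O=P(Oc1ccccc1)(Oc1ccccc1)OC1=C(CC#C[Si](C)(C)C)C[C@@H](O1)[C@@H](O[Si](C(C)C)(C(C)C)C(C)C)CCO[Si](C)(C)C(C)(C)C | intermediate
18 | but-3-ynoic acid | C#CCC(=O)O | starting material
19 | tert-butyl 2,2,2-trichloroacetimidate | CC(C)(C)OC(=N)C(Cl)(Cl)Cl | starting material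
20 | tert-butyl but-3-ynoate | C#CCC(=O)OC(C)(C)C | intermediate
21 | pinacolborane | CC1(C)OBOC1(C)C | starting material
22 | tert-butyl (3E)-4-(4,4,5,5-tetramethyl-1,3,2-dioxaborolan-2-yl)but-3-enoate | CC(C)(C)OC(=O)C/C=C/B1OC(C)(C)C(C)(C)O1 | intermediate
23 | methyl [bis(2,2,2-trifluoroethoxy)phosphoryl]acetate | COC(=O)CP(=O)(OCC(F)(F)F)OCC(F)(F)F | starting material
24 | methyl acrylate | C=CC(=O)OC | starting material
25 | dimethyl 2-[bis(2,2,2-trifluoroethoxy)phosphoryl]pentanedioate (racemic) | COC(=O)CCC(C(=O)OC)P(=O)(OCC(F)(F)F)OCC(F)(F)F | intermediate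
26 | tert-butyl (3E)-4-{(5R)-5-[(1S)-3-[(tert-butyldimethylsilyl)oxy]-1-[(triisopropylsilyl)oxy]propyl]-3-[3-(trimethylsilyl)prop-2-yn-1-yl]-4,5-dihydrofuran-2-yl}but-3-enoate | CC(C)(C)OC(=O)C/C=C/C1=C(CC#C[Si](C)(C)C)C[C@@H](O1)[C@@H](O[Si](C(C)C)(C(C)C)C(C)C)CCO[Si](C)(C)C(C)(C)C | intermediate
27 | tert-butyl (3E)-4-{(5R)-5-[(1S)-3-hydroxy-1-[(triisopropylsilyl)oxy]propyl]-3-(prop-2-yn-1-yl)-4,5-dihydrofuran-2-yl}but-3-enoate | CC(C)(C)OC(=O)C/C=C/C1=C(CC#C)C[C@@H](O1)[C@@H](O[Si](C(C)C)(C(C)C)C(C)C)CCO | intermediate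
28 | tert-butyl (3E)-4-{(5R)-5-[(1S)-3-oxo-1-[(triisopropylsilyl)oxy]propyl]-3-(prop-2-yn-1-yl)-4,5-dihydrofuran-2-yl}but-3-enoate | CC(C)(C)OC(=O)C/C=C/C1=C(CC#C)C[C@@H](O1)[C@@H](O[Si](C(C)C)(C(C)C)C(C)C)CC=O | intermediate
29 | dimethyl (2Z)-2-{(3S)-3-[(2R)-5-[(1E)-4-tert-butoxy-4-oxobut-1-en-1-yl]-4-(prop-2-yn-1-yl)-2,3-dihydrofuran-2-yl]-3-[(triisopropylsilyl)oxy]propylidene}pentanedioate | CC(C)(C)OC(=O)C/C=C/C1=C(CC#C)C[C@@H](O1)[C@@H](O[Si](C(C)C)(C(C)C)C(C)C)C/C=C(/CCC(=O)OC)\C(=O)OC | intermediate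
30 | Diels–Alder adduct (cyclohexene ring B with C6=C7, O13 bridging C13 and C7, 8β-propargyl, 12α-silyloxy) | C#CC[C@]23C[C@@H]4[C@@H](O[Si](C(C)C)(C(C)C)C(C)C)C[C@H]2[C@](C(=O)OC)(CCC(=O)OC)[C@@H](CC(=O)OC(C)(C)C)C=C3O4 | intermediate
31 | water | O | starting material
32 | 12α,13α-dihydroxy 7-ketone (keto diol) | C#CC[C@]23C[C@@H](O)[C@@H](O)C[C@H]2[C@](C(=O)OC)(CCC(=O)OC)[C@@H](CC(=O)OC(C)(C)C)CC3=O | intermediate
33 | 13α-hydroxy-7-oxo 20,12α-lactone | C#CC[C@]23C[C@@H](O)[C@@H]4C[C@H]2[C@](C(=O)O4)(CCC(=O)OC)[C@@H](CC(=O)OC(C)(C)C)CC3=O | intermediate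
34 | 1,1'-thiocarbonyldiimidazole | S=C(n1ccnc1)n1ccnc1 | starting material
35 | 13-O-(imidazol-1-ylcarbonothioyl) derivative of 33 | C#CC[C@]23C[C@@H](OC(=S)n5ccnc5)[C@@H]4C[C@H]2[C@](C(=O)O4)(CCC(=O)OC)[C@@H](CC(=O)OC(C)(C)C)CC3=O | intermediate
36 | tetracyclic 7-ketone with ring D (16-methylene, 20,12α-lactone) | C=C1C[C@]23C[C@H]1[C@@H]4C[C@H]2[C@](C(=O)O4)(CCC(=O)OC)[C@@H](CC(=O)OC(C)(C)C)CC3=O | intermediate
37 | 2,2,2-trifluoroethyl trifluoroacetate | FC(F)(F)COC(=O)C(F)(F)F | starting material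
38 | 4-acetamidobenzenesulfonyl azide | CC(=O)Nc1ccc(cc1)S(=O)(=O)N=[N+]=[N-] | starting material
39 | 6-trifluoroacetyl 7-ketone (C6 epimers and enol, lithium enolate in the flask) | C=C1C[C@]23C[C@H]1[C@@H]4C[C@H]2[C@](C(=O)O4)(CCC(=O)OC)[C@@H](CC(=O)OC(C)(C)C)C(C(=O)C(F)(F)F)C3=O | intermediate
40 | 6-diazo-7-ketone | C=C1C[C@]23C[C@H]1[C@@H]4C[C@H]2[C@](C(=O)O4)(CCC(=O)OC)[C@@H](CC(=O)OC(C)(C)C)C(=[N+]=[N-])C3=O | intermediate
41 | tert-butanol | CC(C)(C)O | starting material
42 | ring-contracted ketene (C6=C7=O) | C=C1C[C@]23C[C@H]1[C@@H]4C[C@H]2[C@](C(=O)O4)(CCC(=O)OC)[C@@H](CC(=O)OC(C)(C)C)C3=C=O | intermediate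
43 | ring-B-contracted 7-tert-butyl ester (6β-epimer drawn; formed with its C6 epimer) | C=C1C[C@]23C[C@H]1[C@@H]4C[C@H]2[C@](C(=O)O4)(CCC(=O)OC)[C@@H](CC(=O)OC(C)(C)C)[C@@H]3C(=O)OC(C)(C)C | intermediate
44 | ring A β-keto tert-butyl ester (enol tautomer drawn) | C=C1C[C@]23C[C@H]1[C@@H]4C[C@H]2[C@]5(C(=O)O4)CCC(O)=C(C(=O)OC(C)(C)C)[C@H]5[C@@H]3C(=O)OC(C)(C)C | intermediate
45 | iodomethane | CI | starting material
46 | 4β-methyl-3-oxo di-tert-butyl ester lactone | C=C1C[C@]23C[C@H]1[C@@H]4C[C@H]2[C@]5(C(=O)O4)CCC(=O)[C@@](C)(C(=O)OC(C)(C)C)[C@H]5[C@@H]3C(=O)OC(C)(C)C | intermediate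
47 | 3β-hydroxy di-tert-butyl ester lactone | C=C1C[C@]23C[C@H]1[C@@H]4C[C@H]2[C@]5(C(=O)O4)CC[C@H](O)[C@@](C)(C(=O)OC(C)(C)C)[C@H]5[C@@H]3C(=O)OC(C)(C)C | intermediate
48 | trimethylsilyl trifluoromethanesulfonate | C[Si](C)(C)OS(=O)(=O)C(F)(F)F | starting material
49 | 3-O-trimethylsilyl bis(trimethylsilyl) ester lactone | C=C1C[C@]23C[C@H]1[C@@H]4C[C@H]2[C@]5(C(=O)O4)CC[C@H](O[Si](C)(C)C)[C@@](C)(C(=O)O[Si](C)(C)C)[C@H]5[C@@H]3C(=O)O[Si](C)(C)C | intermediate
50 | target gibberellin 20,12α-lactone (3β-hydroxy 7,19-diacid) | C=C1C[C@]23C[C@H]1[C@@H]4C[C@H]2[C@]5(C(=O)O4)CC[C@H](O)[C@@](C)(C(=O)O)[C@H]5[C@@H]3C(=O)O | intermediate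
51 | target gibberellin, 3β,12α-dihydroxygibberell-16-ene-7,19,20-trioic acid | C=C1C[C@]23C[C@H]1[C@@H](O)C[C@H]2[C@]1(C(=O)O)CC[C@H](O)[C@@](C)(C(=O)O)[C@H]1[C@@H]3C(=O)O | target

**Summary**

Total step count: 25. Longest linear sequence: 22 steps (steps 1–7 and 11–25).

Steps most likely to fail:

1. Step 15. The propargyl group sits Z on the diene terminus C8 and disfavours the s-cis conformer, so a [1,5]-hydrogen shift from C15 to C5 or thermal decomposition of the enol ether may outrun the cycloaddition. The fallback leaves the propargyl group out of the diene and sets out from lactone 13. O-Phosphorylation as in step 7 gives the des-propargyl ketene acetal phosphate F1, Suzuki coupling with 22 the dienyl dihydrofuran F2, buffered fluoride the primary alcohol F3, Dess–Martin oxidation the aldehyde F4, and Still–Gennari olefination with 25 the triene F5. Its diene terminus now carries only hydrogen inside and should cyclise on milder heating to the 8β-H adduct F6. Aqueous HF then PPTS gives the 8β-H keto lactone F7, and Et3SiCl/imidazole caps the 13-hydroxyl as the triethylsilyl ether F8. The thermodynamic potassium enolate (KOt-Bu, t-BuOH/THF) is then alkylated with propargyl bromide at the ring-fusion carbon C8; the lactone-locked cis B/C fusion leaves only the axial β position, giving the 8β-propargyl silyl ether F9. HF·pyridine removes the silyl group and the route is rejoined at 33.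

2. Step 21. Acyl transfer may go in an unwanted direction (C2 enolate onto the C7 or C19 ester), or the strained trans-fused β-keto ester may reopen by retro-Claisen cleavage. The fallback sets out from 43. Me3SnOH hydrolyses the single methyl ester selectively to the C3 carboxylic acid F10, and 1,1'-carbonyldiimidazole converts it into the C3 acyl imidazolide F11. LiN(SiMe3)2 (excess) then generates the tert-butyl ester enolate at C4, which is acylated intramolecularly by the only activated carbonyl (directed Claisen acylation); an enolate formed at C2 instead can exchange by proton transfer and has no reactive acceptor of its own. The route is rejoined at 44.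

3. Step 18. Hydrogen transfer to the C13 radical before ring closure would give simple deoxygenation, and the hindered thiocarbonyl group may fragment slowly. The fallback sets out from 33. Appel iodination (I2, PPh3, imidazole) gives the 13β-iodide F12 (inversion; the configuration is irrelevant). Et3B/O2-initiated iodine-atom-transfer cyclisation, in which no hydride source competes with ring closure, gives the 17-iodo-16-methylene compound F13 as an E/Z mixture. Bu3SnH/AIBN reduction of the C–I bond rejoins the route at 36.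

**Further compounds**

F1 | step 15 | (5R)-5-[(1S)-3-[(tert-butyldimethylsilyl)oxy]-1-[(triisopropylsilyl)oxy]propyl]-4,5-dihydrofuran-2-yl diphenyl phosphate | O=P(Oc1ccccc1)(Oc1ccccc1)OC1=CC[C@@H](O1)[C@@H](O[Si](C(C)C)(C(C)C)C(C)C)CCO[Si](C)(C)C(C)(C)C
F2 | step 15 | des-propargyl dienyl dihydrofuran (bis-silyl ether) | CC(C)(C)OC(=O)C/C=C/C1=CC[C@@H](O1)[C@@H](O[Si](C(C)C)(C(C)C)C(C)C)CCO[Si](C)(C)C(C)(C)C
F3 | step 15 | des-propargyl primary alcohol | CC(C)(C)OC(=O)C/C=C/C1=CC[C@@H](O1)[C@@H](O[Si](C(C)C)(C(C)C)C(C)C)CCO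
F4 | step 15 | des-propargyl aldehyde | CC(C)(C)OC(=O)C/C=C/C1=CC[C@@H](O1)[C@@H](O[Si](C(C)C)(C(C)C)C(C)C)CC=O
F5 | step 15 | des-propargyl Z-triene | CC(C)(C)OC(=O)C/C=C/C1=CC[C@@H](O1)[C@@H](O[Si](C(C)C)(C(C)C)C(C)C)C/C=C(/CCC(=O)OC)\C(=O)OC
F6 | step 15 | des-propargyl Diels–Alder adduct (8β-H) | [H][C@]23C[C@@H]4[C@@H](O[Si](C(C)C)(C(C)C)C(C)C)C[C@H]2[C@](C(=O)OC)(CCC(=O)OC)[C@@H](CC(=O)OC(C)(C)C)C=C3O4
F7 | step 15 | 8β-H 13α-hydroxy-7-oxo 20,12α-lactone | [H][C@]23C[C@@H](O)[C@@H]4C[C@H]2[C@](C(=O)O4)(CCC(=O)OC)[C@@H](CC(=O)OC(C)(C)C)CC3=O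
F8 | step 15 | 13-O-triethylsilyl ether of F7 | [H][C@]23C[C@@H](O[Si](CC)(CC)CC)[C@@H]4C[C@H]2[C@](C(=O)O4)(CCC(=O)OC)[C@@H](CC(=O)OC(C)(C)C)CC3=O
F9 | step 15 | 8β-propargyl 13-O-triethylsilyl keto lactone | C#CC[C@]23C[C@@H](O[Si](CC)(CC)CC)[C@@H]4C[C@H]2[C@](C(=O)O4)(CCC(=O)OC)[C@@H](CC(=O)OC(C)(C)C)CC3=O
F10 | step 21 | C3 carboxylic acid derived from 43 | C=C1C[C@]23C[C@H]1[C@@H]4C[C@H]2[C@](C(=O)O4)(CCC(=O)O)[C@@H](CC(=O)OC(C)(C)C)[C@@H]3C(=O)OC(C)(C)C
F11 | step 21 | C3 acyl imidazolide | C=C1C[C@]23C[C@H]1[C@@H]4C[C@H]2[C@](C(=O)O4)(CCC(=O)n5ccnc5)[C@@H](CC(=O)OC(C)(C)C)[C@@H]3C(=O)OC(C)(C)C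
F12 | step 18 | 13β-iodo-7-oxo 20,12α-lactone | C#CC[C@]23C[C@H](I)[C@@H]4C[C@H]2[C@](C(=O)O4)(CCC(=O)OC)[C@@H](CC(=O)OC(C)(C)C)CC3=O
F13 | step 18 | 17-iodo-16-methylene tetracyclic ketone (E/Z mixture) | IC=C1C[C@]23C[C@H]1[C@@H]4C[C@H]2[C@](C(=O)O4)(CCC(=O)OC)[C@@H](CC(=O)OC(C)(C)C)CC3=O
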